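## Retrosynthetic overview

1. Target 16 ⇐ bis(silyloxy)quinone 15 by Si–O hydrolysis in the work-up.
2. 15 ⇐ two molecules of cyclobutenedione 14 + bis(siloxyalkyne) 9 by a twofold Ni(0)-catalysed C–C activation/alkyne-insertion ring expansion (4 → 6). Both quinone rings are formed last, in one operation.
3. 9 ⇐ heptadeca-1,16-diyne 6 by acetylide oxygenation and O-silylation; 6 ⇐ 1,5-dibromopentane 1 + two molecules of 6-bromohex-1-yne 2 by Cu-catalysed sp3–sp3 coupling.
4. 14 ⇐ dimethyl squarate 11 ⇐ squaric acid 10 (the four-membered ring is bought).

**Assumption:** the target has no stereocentre and no stereogenic C=C (it is achiral), so the constitution alone defines it; the linker is read from the SMILES as thirteen CH2 groups between the two quinone rings.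

**Bookkeeping convention:** the route is bidirectional. Where two molecules of one compound are built into a product, the compound stands once on the Reactants line (marked 2 equiv) and its second molecule stands once more on the "Reagents that add atoms" line, so that each step balances atom for atom as written.

## Route

Step 1
Reactants: 1 1,5-dibromopentane; 2 6-bromohex-1-yne (2 equiv)
Product: 6 heptadeca-1,16-diyne, via pentane-1,5-diylbis(magnesium bromide) 3 (not isolated), via (6-bromohex-1-yn-1-yl)magnesium chloride 4 (not isolated), via heptadeca-1,16-diyne-1,17-diylbis(magnesium chloride) 5 (not isolated)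
Conditions: flask A: 1 (1.0 equiv), Mg, THF, 40 °C; flask B: 2 (2.3 equiv), i-PrMgCl (2.3 equiv), THF, 0 °C → rt; add A to B slowly, Li2CuCl4 (5 mol %), NMP, THF, −10 °C → rt; 1 M HCl
Reagents that add atoms: 6-bromohex-1-yne 2 (second molecule), C#CCCCCBr
Why: Kochi-type copper-catalysed sp3–sp3 Grignard cross-coupling in which the primary bromide of each of two molecules of 4 couples with one C–Mg end of the di-Grignard 3 (C6 + C5 + C6 = C17), while the acidic alkyne C–H is masked in situ as a magnesium acetylide (a non-transferable ligand on copper) and is restored on acidic work-up; no stereocentre is formed.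

Step 2
Reactants: 6 heptadeca-1,16-diyne
Product: 9 1,17-bis(triisopropylsilyloxy)heptadeca-1,16-diyne, via 1,17-dilithioheptadeca-1,16-diyne 7 (not isolated), via dilithium heptadeca-1,16-diyne-1,17-bis(olate) 8 (not isolated)
Conditions: n-BuLi (2.1 equiv), THF, −78 °C; LiOOt-Bu (2.3 equiv, from t-BuOOH + LiHMDS), THF, −78 → 0 °C; TIPSOTf (2.5 equiv), −78 → 0 °C
Reagents that add atoms: lithium tert-butyl peroxide, [Li]OOC(C)(C)C (made in the flask from tert-butyl hydroperoxide, CC(C)(C)OO); lithium tert-butyl peroxide (second molecule), [Li]OOC(C)(C)C; triisopropylsilyl trifluoromethanesulfonate, CC(C)[Si](OS(=O)(=O)C(F)(F)F)(C(C)C)C(C)C; triisopropylsilyl trifluoromethanesulfonate (second molecule), CC(C)[Si](OS(=O)(=O)C(F)(F)F)(C(C)C)C(C)C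
Why: Electrophilic oxygenation of each lithium acetylide terminus by one molecule of lithium tert-butyl peroxide gives the lithium ynolate, which the hard, hindered silyl triflate traps on oxygen to give the silyl ynol ether (acetylide oxidation/ynolate O-silylation, run at both ends); no stereocentre is formed.

Step 3
Reactants: 10 squaric acid
Product: 11 dimethyl squarate
Conditions: HC(OMe)3 (excess), MeOH, reflux
Reagents that add atoms: trimethyl orthoformate, COC(OC)OC; trimethyl orthoformate (second molecule), COC(OC)OC
Why: O-methylation of both OH groups of the strongly acidic vinylogous diacid by the orthoester (one methyl per orthoester molecule), which also scavenges the water and drives the vinylogous esterification to completion.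

Step 4
Reactants: 11 dimethyl squarate
Product: 14 3-methoxy-4-methylcyclobut-3-ene-1,2-dione, via lithium 2,3-dimethoxy-1-methyl-4-oxocyclobut-2-en-1-olate 12 (not isolated), via 2,3-dimethoxy-1-methyl-4-oxocyclobut-2-en-1-yl trifluoroacetate 13 (not isolated)
Conditions: MeLi (1.05 equiv), THF, −78 °C; TFAA (1.2 equiv), −78 °C; aq NH4Cl, → rt
Reagents that add atoms: methyllithium, C[Li]; water, O
Why: 1,2-addition of MeLi to one squarate carbonyl, then trifluoroacetylation of the tertiary alkoxide and ionisation/hydrolysis with allylic transposition and loss of methanol unmasks the dione; the carbinol centre of 12/13 is racemic and is destroyed.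

Step 5
Reactants: 9 1,17-bis(triisopropylsilyloxy)heptadeca-1,16-diyne; 14 3-methoxy-4-methylcyclobut-3-ene-1,2-dione (2 equiv)
Product: 16 3,3'-(tridecane-1,13-diyl)bis(2-hydroxy-5-methoxy-6-methylcyclohexa-2,5-diene-1,4-dione), via bis(triisopropylsilyl) ether bisquinone 15 (not isolated)
Conditions: Ni(cod)2 (20 mol %), PPh3 (40 mol %), 14 (2.3 equiv, slow addition), toluene, 0 → 40 °C; then 1 M HCl, THF, 0 °C → rt
Reagents that add atoms: 3-methoxy-4-methylcyclobut-3-ene-1,2-dione 14 (second molecule), COC1=C(C)C(=O)C1=O
Why: Proposed new method: strain-driven oxidative addition of Ni(0) into the C1–C2 acyl–acyl bond of 14 gives a nickelacyclopentenedione; the nucleophilic chain-bearing carbon of the siloxyalkyne then inserts into the more electrophilic Ni–acyl bond (the acyl on the OMe-bearing carbon, the same carbonyl that hard nucleophiles attack in 14) with Ni going to the O-bearing carbon, and acyl–vinyl reductive elimination closes the six-membered quinone and returns Ni(0), so the chain ends up beside the C=O flanked by OMe and the OSi beside the C=O flanked by Me, once at each alkyne terminus with one molecule of 14 each; the bulky tetrasubstituted silyloxyquinone 15 is a weak ligand for Ni(0), which allows turnover, and the vinylogous silyl esters are hydrolysed by dilute acid; the closest known reaction types are the stoichiometric maleoylcobalt–alkyne quinone synthesis and the Ni(0)-catalysed ring expansion of cyclobutenones with alkynes to phenols; no stereocentre is formed.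

## Compound list

1 | 1,5-dibromopentane | BrCCCCCBr | starting material
2 | 6-bromohex-1-yne | C#CCCCCBr | starting material
3 | pentane-1,5-diylbis(magnesium bromide) | Br[Mg]CCCCC[Mg]Br | intermediate
4 | (6-bromohex-1-yn-1-yl)magnesium chloride | Cl[Mg]C#CCCCCBr | intermediate
5 | heptadeca-1,16-diyne-1,17-diylbis(magnesium chloride) | Cl[Mg]C#CCCCCCCCCCCCCCC#C[Mg]Cl | intermediate
6 | heptadeca-1,16-diyne | C#CCCCCCCCCCCCCCC#C | intermediate
7 | 1,17-dilithioheptadeca-1,16-diyne | [Li]C#CCCCCCCCCCCCCCC#C[Li] | intermediate
8 | dilithium heptadeca-1,16-diyne-1,17-bis(olate) | [Li]OC#CCCCCCCCCCCCCCC#CO[Li] | intermediate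
9 | 1,17-bis(triisopropylsilyloxy)heptadeca-1,16-diyne | CC(C)[Si](C(C)C)(C(C)C)OC#CCCCCCCCCCCCCCC#CO[Si](C(C)C)(C(C)C)C(C)C | intermediate
10 | squaric acid (3,4-dihydroxycyclobut-3-ene-1,2-dione) | OC1=C(O)C(=O)C1=O | starting material
11 | dimethyl squarate (3,4-dimethoxycyclobut-3-ene-1,2-dione) | COC1=C(OC)C(=O)C1=O | intermediate
12 | lithium 2,3-dimethoxy-1-methyl-4-oxocyclobut-2-en-1-olate (racemic) | [Li]OC1(C)C(=O)C(OC)=C1OC | intermediate
13 | 2,3-dimethoxy-1-methyl-4-oxocyclobut-2-en-1-yl trifluoroacetate (racemic) | CC1(OC(=O)C(F)(F)F)C(=O)C(OC)=C1OC | intermediate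
14 | 3-methoxy-4-methylcyclobut-3-ene-1,2-dione | COC1=C(C)C(=O)C1=O | intermediate
15 | 3,3'-(tridecane-1,13-diyl)bis[5-methoxy-6-methyl-2-(triisopropylsilyloxy)cyclohexa-2,5-diene-1,4-dione] | COC1=C(C)C(=O)C(O[Si](C(C)C)(C(C)C)C(C)C)=C(CCCCCCCCCCCCCC2=C(O[Si](C(C)C)(C(C)C)C(C)C)C(=O)C(C)=C(OC)C2=O)C1=O | intermediate
16 | 3,3'-(tridecane-1,13-diyl)bis(2-hydroxy-5-methoxy-6-methylcyclohexa-2,5-diene-1,4-dione), achiral | COC1=C(C)C(=O)C(O)=C(CCCCCCCCCCCCCC2=C(O)C(=O)C(C)=C(OC)C2=O)C1=O | target

## Summary

Total step count: 5. Longest linear sequence: 3 steps (1 → 2 → 5, or 3 → 4 → 5).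

## Steps most likely to fail

**Step 5 (proposed new Ni-catalysed double ring expansion).** The risks are catalyst turnover, decarbonylation of the nickelacycle, and the regiochemistry of alkyne insertion at each ring. The fallback is the stoichiometric maleoylcobalt quinone synthesis, a known reaction type. It sets out from 14 and 9. 14 is treated with ClCo(PPh3)3 in benzene at rt, which inserts into the acyl–acyl bond and gives the isolable complex chlorido(2-methoxy-3-methylmaleoyl)bis(triphenylphosphane)cobalt(III) F1. F1 (2.2 equiv, one molecule per alkyne terminus) is then combined with 9 and AgBF4 in MeCN at rt (chloride abstraction, alkyne insertion, reductive elimination). This comes back to the route at 15, which is desilylated with dilute HCl exactly as in step 5. Because the metal is stoichiometric, turnover and product inhibition no longer matter; the regiochemistry of insertion would still have to be confirmed by HMBC.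

**Step 2 (twofold acetylide oxygenation/O-silylation).** The risks are incomplete oxygenation at one terminus and C-silylation. The fallback reaches the same bis-ynolate by ester homologation with a Kowalski-type 1,2-shift. It sets out from 6. Both terminal alkynes are cleaved oxidatively (RuCl3 cat., NaIO4, CCl4/MeCN/H2O) to pentadecanedioic acid F2. F2 is esterified (EtOH, H2SO4, reflux) to diethyl pentadecanedioate F3. F3 is treated with LiCHBr2 (2 equiv or more; from CH2Br2 and LiTMP, THF, −78 °C) and LiHMDS to give 1,1,17,17-tetrabromoheptadecane-2,16-dione F4 as its lithium bis-enolate, not isolated. n-BuLi (−78 °C → rt) then induces bromine–lithium exchange and rearrangement at both ends. This comes back to the route at the bis-ynolate 8, which is silylated with TIPSOTf to 9.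

**Step 1 (double Cu-catalysed coupling with the alkyne masked only as its magnesium salt).** The risks are mono-coupling and interference by the acetylide. The fallback builds the saturated chain first and introduces the alkynes afterwards by SN2. It sets out from 1. The di-Grignard 3 is coupled with 1-bromo-4-chlorobutane (ClCCCCBr, 2.3 equiv; Li2CuCl4 cat., THF, 0 °C; only the C–Br bond reacts) to give 1,13-dichlorotridecane F5. F5 is treated with lithium acetylide–ethylenediamine complex (2.5 equiv, DMSO, NaI cat., rt). This comes back to the route at 6.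

## Further compounds

F1 | step 5 | chlorido(2-methoxy-3-methylmaleoyl)bis(triphenylphosphane)cobalt(III) | COC1=C(C)C(=O)[Co-2](Cl)([P+](c2ccccc2)(c2ccccc2)c2ccccc2)([P+](c2ccccc2)(c2ccccc2)c2ccccc2)C1=O
F2 | step 2 | pentadecanedioic acid | OC(=O)CCCCCCCCCCCCCC(=O)O
F3 | step 2 | diethyl pentadecanedioate | CCOC(=O)CCCCCCCCCCCCCC(=O)OCC
F4 | step 2 | 1,1,17,17-tetrabromoheptadecane-2,16-dione | BrC(Br)C(=O)CCCCCCCCCCCCCC(=O)C(Br)Br
F5 | step 1 | 1,13-dichlorotridecane | ClCCCCCCCCCCCCCCl
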